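**Retrosynthetic overview**

1. The strategy rests on ring A: its C5–C6–C7 segment is a masked acetoacetyl unit (a 2,2-dimethyl-1,3-dioxin-4-one), and its C4a=C8a bond is the enol ether double bond of ring C, a (2S)-2-aryl-2,3-dihydro-4H-pyran-4-one, with the prenyl group already on C8.
2. The target comes from its 2'-O-methoxymethyl ether 24, and ring A of 24 is opened at the C4a–C5 bond to the dioxinone-bearing pyranone 20 (acylketene formation, then six-electron electrocyclization).
3. 20 comes from pyranone 12 and the prenylated dioxinone dienol silyl ether 18 by vinylogous Mukaiyama–Michael addition (C8–C8a bond) followed by Saegusa oxidation.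
4. 12 comes from ring B aldehyde 9 and Danishefsky's diene 10 by asymmetric hetero-Diels–Alder reaction, which sets C2; 9 is made from (4-hydroxyphenyl)acetonitrile, and 18 from 2,2,6-trimethyl-4H-1,3-dioxin-4-one and prenyl bromide.
5. Ring order: ring B (purchased arene), then ring C (step 6), then ring A (step 11).

Key step: step 11

Assumption: the titanium catalyst made from (S)-H8-BINOL is taken to deliver the diene to the Si face of aldehyde 9, which gives the (2S) pyranone; if the facial sense proved to be the reverse, the (R)-ligand would be used and nothing else changes.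

Abbreviation used in names: Ar = 2-(methoxymethoxy)-5-(2-methylbut-3-en-2-yl)phenyl.

**Route**

Step 1
Reactants: 1 (4-hydroxyphenyl)acetonitrile
Product: 2 [4-(methoxymethoxy)phenyl]acetonitrile
Conditions: MeOCH2Cl, iPr2NEt, CH2Cl2, 0 °C to rt
Reagents that add atoms: chloromethyl methyl ether, COCCl
Why: O-alkylation of the phenol (Williamson-type acetal formation) should be clean under amine base without touching the benzylic nitrile, and the methoxymethyl ether later serves as the ortho-directing group.

Step 2
Reactants: 2 [4-(methoxymethoxy)phenyl]acetonitrile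
Product: 4 2-[4-(methoxymethoxy)phenyl]-2-methylpropanenitrile, via monomethyl nitrile 3 (not isolated)
Conditions: NaH (2.5 equiv), MeI (3 equiv), THF–DMF, 0 °C to rt
Reagents that add atoms: iodomethane, CI
Why: exhaustive α-alkylation of an arylacetonitrile anion is a standard way to a benzylic quaternary carbon, the second methylation following the first in the same flask.

Step 3
Reactants: 4 2-[4-(methoxymethoxy)phenyl]-2-methylpropanenitrile
Product: 6 2-[4-(methoxymethoxy)phenyl]-2-methylpropanal, via iminoalane 5 (not isolated)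
Conditions: iBu2AlH, toluene, −78 °C to 0 °C; then 1 M aq. HCl, 0 °C, short contact
Reagents that add atoms: water, O
Why: partial reduction of a tertiary nitrile by the aluminium hydride stops at the N-aluminated aldimine, which brief cold hydrolysis converts into the non-enolizable aldehyde while the aryl acetal should survive.

Step 4
Reactants: 6 2-[4-(methoxymethoxy)phenyl]-2-methylpropanal
Product: 7 1-(methoxymethoxy)-4-(2-methylbut-3-en-2-yl)benzene
Conditions: Ph3PCH3Br, KOtBu, THF, 0 °C to rt
Reagents that add atoms: methyltriphenylphosphonium bromide, C[P+](c1ccccc1)(c1ccccc1)c1ccccc1.[Br-]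
Why: Wittig methylenation of a hindered but non-enolizable aldehyde with the unstabilized ylide should complete the 1,1-dimethylallyl group.

Step 5
Reactants: 7 1-(methoxymethoxy)-4-(2-methylbut-3-en-2-yl)benzene
Product: 9 2-(methoxymethoxy)-5-(2-methylbut-3-en-2-yl)benzaldehyde, via aryllithium 8 (not isolated)
Conditions: n-BuLi, TMEDA, Et2O, 0 °C; then DMF, 0 °C to rt; H2O
Reagents that add atoms: N,N-dimethylformamide, CN(C)C=O
Why: directed ortho-metalation by the methoxymethoxy group followed by formylation should be regioselective because the two ortho positions are equivalent and the quaternary benzylic carbon offers no acidic hydrogen.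

Step 6
Reactants: 9 2-(methoxymethoxy)-5-(2-methylbut-3-en-2-yl)benzaldehyde; 10 (E)-1-methoxy-3-(trimethylsilyloxy)buta-1,3-diene
Product: 12 (2S)-2-[2-(methoxymethoxy)-5-(2-methylbut-3-en-2-yl)phenyl]-2,3-dihydro-4H-pyran-4-one, via open-chain aldol adduct 11 (not isolated)
Conditions: Ti(OiPr)4 (20 mol%), (S)-H8-BINOL (22 mol%), 4 Å molecular sieves, toluene, 0 °C; then CF3CO2H (cat.), CH2Cl2, 0 °C
Reagents that add atoms: none
Why: catalytic asymmetric hetero-Diels–Alder reaction of an aromatic aldehyde with Danishefsky's diene (Mukaiyama aldol pathway, then acid-induced ring closure with loss of methanol and the silyl group) should give the dihydropyranone, the chiral titanium binaphtholate blocking the Re face of the aldehyde so that C–C bond formation on the Si face sets C2 as S.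

Step 7
Reactants: 13 2,2,6-trimethyl-4H-1,3-dioxin-4-one; 14 1-bromo-3-methylbut-2-ene
Product: 16 2,2-dimethyl-6-(4-methylpent-3-en-1-yl)-4H-1,3-dioxin-4-one, via lithium dienolate 15 (not isolated)
Conditions: LiN(iPr)2, THF–DMPU, −78 °C; then 14, −78 °C to −20 °C
Reagents that add atoms: none
Why: γ-alkylation of the extended (vinylogous) dioxinone enolate with a reactive allylic bromide should be favoured over α-attack in the presence of the dipolar cosolvent.

Step 8
Reactants: 16 2,2-dimethyl-6-(4-methylpent-3-en-1-yl)-4H-1,3-dioxin-4-one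
Product: 18 2,2-dimethyl-6-(4-methylpent-3-en-1-ylidene)-4-(trimethylsilyloxy)-6H-1,3-dioxine, via lithium dienolate 17 (not isolated)
Conditions: LiN(iPr)2, THF, −78 °C; then Me3SiCl, −78 °C to 0 °C; non-aqueous work-up
Reagents that add atoms: chlorotrimethylsilane, C[Si](C)(C)Cl
Why: kinetic deprotonation at the γ-methylene and O-silylation is the established way to dioxinone-derived dienol silyl ethers, and the exocyclic alkene geometry is of no consequence.

Step 9
Reactants: 12 (2S)-2-[2-(methoxymethoxy)-5-(2-methylbut-3-en-2-yl)phenyl]-2,3-dihydro-4H-pyran-4-one; 18 2,2-dimethyl-6-(4-methylpent-3-en-1-ylidene)-4-(trimethylsilyloxy)-6H-1,3-dioxine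
Product: 19 (2S)-2-Ar-6-[1-(2,2-dimethyl-4-oxo-4H-1,3-dioxin-6-yl)-4-methylpent-3-enyl]-4-(trimethylsilyloxy)-3,6-dihydro-2H-pyran
Conditions: Me3SiOTf (10 mol%), CH2Cl2, −78 °C; Et3N quench, non-aqueous work-up, used crude
Reagents that add atoms: none
Why: vinylogous Mukaiyama–Michael addition, in which the silyl triflate turns the vinylogous ester into a 4-silyloxy oxocarbenium ion that the γ-carbon of the dienol ether attacks at C6 (axially, anti to the aryl group, so 2,6-trans is expected), with silyl transfer giving the regiodefined C4=C5 enol ether; both new stereocentres are removed later, so their ratio is irrelevant.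

Step 10
Reactants: 19 (2S)-2-Ar-6-[1-(2,2-dimethyl-4-oxo-4H-1,3-dioxin-6-yl)-4-methylpent-3-enyl]-4-(trimethylsilyloxy)-3,6-dihydro-2H-pyran
Product: 20 (2S)-6-[1-(2,2-dimethyl-4-oxo-4H-1,3-dioxin-6-yl)-4-methylpent-3-enyl]-2-Ar-2,3-dihydro-4H-pyran-4-one
Conditions: Pd(OAc)2 (1.1 equiv), MeCN, rt
Reagents that add atoms: none
Why: Ito–Saegusa oxidation, in which the divalent palladium enolate formed at C5 can only eliminate the single β-hydrogen on C6, should restore the C5=C6 enol ether double bond without touching C2 or the isolated alkenes.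

Step 11
Reactants: 20 (2S)-6-[1-(2,2-dimethyl-4-oxo-4H-1,3-dioxin-6-yl)-4-methylpent-3-enyl]-2-Ar-2,3-dihydro-4H-pyran-4-one
Product: 24 (2S)-5,7-dihydroxy-2-[2-(methoxymethoxy)-5-(2-methylbut-3-en-2-yl)phenyl]-8-(3-methylbut-2-enyl)-2,3-dihydro-4H-chromen-4-one, via acylketene 21 (not isolated), via dienol ketene 22 (not isolated), via cyclohexadienone 23 (not isolated)
Conditions: slow addition of 20 to refluxing dry toluene (final 0.002 M), 110 °C, N2
Reagents that add atoms: none
Why: Proposed new method: at 110 °C the dioxinone should undergo retro-[4+2] loss of acetone to acylketene 21 (C5 is the ketene carbon), whose C7 ketone enolizes towards the doubly activated C8–H to give dienylketene 22, a triene C4a=C8a–C8=C7–C6=C5 that ends in the ketene. Ring A is then expected to close by a thermal disrotatory six-electron electrocyclization, equivalent to a 6-endo C-acylation of the nucleophilic α-carbon C4a of the vinylogous ester by C5, which forms the C4a–C5 bond; cyclohexadienone 23 aromatizes by two proton shifts to the 5,7-dihydroxyarene. The closest known reactions are the thermolysis of dioxinones to acylketenes used in biomimetic resorcylate synthesis and the dienylketene electrocyclization that ends the Danheiser benzannulation, but their combination on a pyranone enol ether has not been shown. No stereocentre is created, since the side-chain centre C8 and the transient C4a centre both become sp2, and C2 sees only neutral thermal conditions. The step needs ring closure at C4a to outrun ketene dimerization and capture by stray nucleophiles, which high dilution and dry conditions should secure, while the usual O-acylation to a 2-pyranone is excluded because the oxygen on C8a is the ring ether O1. The prenyl group is bonded to C8 before the ring exists, so its place between O1 and the 7-hydroxyl is fixed by construction.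

Step 12
Reactants: 24 (2S)-5,7-dihydroxy-2-[2-(methoxymethoxy)-5-(2-methylbut-3-en-2-yl)phenyl]-8-(3-methylbut-2-enyl)-2,3-dihydro-4H-chromen-4-one
Product: 25 (2S)-5,7-dihydroxy-2-[2-hydroxy-5-(2-methylbut-3-en-2-yl)phenyl]-8-(3-methylbut-2-enyl)-2,3-dihydro-4H-chromen-4-one
Conditions: 3 M aq. HCl–MeOH (1:10), 40 °C, stopped at full conversion
Reagents that add atoms: none
Why: acid-catalysed acetal methanolysis should remove the single aryl methoxymethyl ether under conditions mild enough to spare the prenyl group next to the 7-hydroxyl, the 1,1-dimethylallyl group and the C2 stereocentre.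

**Compound list**

1 | (4-hydroxyphenyl)acetonitrile | N#CCc1ccc(O)cc1 | starting material
2 | [4-(methoxymethoxy)phenyl]acetonitrile | N#CCc1ccc(OCOC)cc1 | intermediate
3 | 2-[4-(methoxymethoxy)phenyl]propanenitrile (racemic, not isolated) | CC(C#N)c1ccc(OCOC)cc1 | intermediate
4 | 2-[4-(methoxymethoxy)phenyl]-2-methylpropanenitrile | CC(C)(C#N)c1ccc(OCOC)cc1 | intermediate
5 | N-(diisobutylaluminio)-2-[4-(methoxymethoxy)phenyl]-2-methylpropan-1-imine (not isolated) | CC(C)C[Al](CC(C)C)N=CC(C)(C)c1ccc(OCOC)cc1 | intermediate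
6 | 2-[4-(methoxymethoxy)phenyl]-2-methylpropanal | CC(C)(C=O)c1ccc(OCOC)cc1 | intermediate
7 | 1-(methoxymethoxy)-4-(2-methylbut-3-en-2-yl)benzene | C=CC(C)(C)c1ccc(OCOC)cc1 | intermediate
8 | [2-(methoxymethoxy)-5-(2-methylbut-3-en-2-yl)phenyl]lithium (not isolated) | [Li]c1cc(C(C)(C)C=C)ccc1OCOC | intermediate
9 | 2-(methoxymethoxy)-5-(2-methylbut-3-en-2-yl)benzaldehyde | O=Cc1cc(C(C)(C)C=C)ccc1OCOC | intermediate
10 | (E)-1-methoxy-3-(trimethylsilyloxy)buta-1,3-diene | CO/C=C/C(=C)O[Si](C)(C)C | starting material
11 | (1E,5S)-1-methoxy-5-Ar-5-(trimethylsilyloxy)pent-1-en-3-one (not isolated) | C=CC(C)(C)c1ccc(OCOC)c([C@@H](O[Si](C)(C)C)CC(=O)/C=C/OC)c1 | intermediate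
12 | (2S)-2-[2-(methoxymethoxy)-5-(2-methylbut-3-en-2-yl)phenyl]-2,3-dihydro-4H-pyran-4-one | C=CC(C)(C)c1ccc(OCOC)c([C@@H]2CC(=O)C=CO2)c1 | intermediate
13 | 2,2,6-trimethyl-4H-1,3-dioxin-4-one | CC1=CC(=O)OC(C)(C)O1 | starting material
14 | 1-bromo-3-methylbut-2-ene (prenyl bromide) | CC(C)=CCBr | starting material
15 | lithium 2,2-dimethyl-6-methylidene-6H-1,3-dioxin-4-olate (not isolated) | [Li]OC1=CC(=C)OC(C)(C)O1 | intermediate
16 | 2,2-dimethyl-6-(4-methylpent-3-en-1-yl)-4H-1,3-dioxin-4-one | CC(C)=CCCC1=CC(=O)OC(C)(C)O1 | intermediate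
17 | lithium 2,2-dimethyl-6-(4-methylpent-3-en-1-ylidene)-6H-1,3-dioxin-4-olate (not isolated) | [Li]OC1=CC(=CCC=C(C)C)OC(C)(C)O1 | intermediate
18 | 2,2-dimethyl-6-(4-methylpent-3-en-1-ylidene)-4-(trimethylsilyloxy)-6H-1,3-dioxine (mixture of exocyclic alkene isomers) | CC(C)=CCC=C1C=C(O[Si](C)(C)C)OC(C)(C)O1 | intermediate
19 | (2S)-2-Ar-6-[1-(2,2-dimethyl-4-oxo-4H-1,3-dioxin-6-yl)-4-methylpent-3-enyl]-4-(trimethylsilyloxy)-3,6-dihydro-2H-pyran (mixture at C6 and the side-chain carbon, 2,6-trans expected to predominate) | C=CC(C)(C)c1ccc(OCOC)c([C@@H]2CC(O[Si](C)(C)C)=CC(C(CC=C(C)C)C3=CC(=O)OC(C)(C)O3)O2)c1 | intermediate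
20 | (2S)-6-[1-(2,2-dimethyl-4-oxo-4H-1,3-dioxin-6-yl)-4-methylpent-3-enyl]-2-[2-(methoxymethoxy)-5-(2-methylbut-3-en-2-yl)phenyl]-2,3-dihydro-4H-pyran-4-one (mixture of epimers at the side-chain carbon) | C=CC(C)(C)c1ccc(OCOC)c([C@@H]2CC(=O)C=C(C(CC=C(C)C)C3=CC(=O)OC(C)(C)O3)O2)c1 | intermediate
21 | 4-[(2S)-2-Ar-4-oxo-3,4-dihydro-2H-pyran-6-yl]-7-methylocta-1,6-diene-1,3-dione (acylketene, not isolated) | C=CC(C)(C)c1ccc(OCOC)c([C@@H]2CC(=O)C=C(C(CC=C(C)C)C(=O)C=C=O)O2)c1 | intermediate
22 | 3-hydroxy-4-[(2S)-2-Ar-4-oxo-3,4-dihydro-2H-pyran-6-yl]-7-methylocta-1,3,6-trien-1-one (enol of 21, pyranyl carbon and ketene CH cis on the enol double bond, not isolated) | C=CC(C)(C)c1ccc(OCOC)c([C@@H]2CC(=O)C=C(/C(CC=C(C)C)=C(/O)C=C=O)O2)c1 | intermediate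
23 | (2S)-7-hydroxy-2-Ar-8-(3-methylbut-2-enyl)-2,3-dihydro-4H-chromene-4,5(4aH)-dione (mixture at C4a, not isolated) | C=CC(C)(C)c1ccc(OCOC)c([C@@H]2CC(=O)C3C(=O)C=C(O)C(CC=C(C)C)=C3O2)c1 | intermediate
24 | (2S)-5,7-dihydroxy-2-[2-(methoxymethoxy)-5-(2-methylbut-3-en-2-yl)phenyl]-8-(3-methylbut-2-enyl)-2,3-dihydro-4H-chromen-4-one | C=CC(C)(C)c1ccc(OCOC)c([C@@H]2CC(=O)c3c(O)cc(O)c(CC=C(C)C)c3O2)c1 | intermediate
25 | (2S)-5,7-dihydroxy-2-[2-hydroxy-5-(2-methylbut-3-en-2-yl)phenyl]-8-(3-methylbut-2-enyl)-2,3-dihydro-4H-chromen-4-one (CID51040684) | C=CC(C)(C)c1ccc(O)c([C@@H]2CC(=O)c3c(O)cc(O)c(CC=C(C)C)c3O2)c1 | target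

**Step count**

Total steps: 12. Longest linear sequence: 10 steps (steps 1 to 6, then 9 to 12); steps 7 and 8 form the side branch.

**Steps most likely to fail**

1. Step 11. Ring closure at C4a may be outrun by ketene dimerization, by capture of the ketene by traces of water, or by slow enolization towards C8 that leaves the ketene time to react with the prenyl alkene. The fallback sets out from 20 and comes back at 24, replacing the pericyclic closure by a stepwise ionic one built from known reaction types. Heating 20 in toluene at 110 °C with methanol (5 equiv) would capture the acylketene, a well-established dioxinone reaction, as methyl 4-[(2S)-2-Ar-4-oxo-3,4-dihydro-2H-pyran-6-yl]-7-methyl-3-oxooct-6-enoate F1. Treatment of F1 with NaOMe in MeOH at 0 °C would then effect a Claisen (Dieckmann-type) condensation, the C8 carbanion attacking the ester through C4a as in the base-mediated closure of polyketo esters to acylphloroglucinols, and loss of methanol with aromatization would give 24. The low temperature is chosen to keep base-induced opening at C2 slow.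

2. Step 9. The γ-substituted dienol ether 18 may add sluggishly or through its α-carbon, and the silyl triflate may begin to ionize the aryl methoxymethyl acetal. The fallback sets out from 12 and 13 and comes back at 20, attaching the prenyl group after the pyranone–dioxinone bond. 13 would be converted (LiN(iPr)2, then Me3SiCl) into the unhindered parent dienol ether 2,2-dimethyl-6-methylidene-4-(trimethylsilyloxy)-6H-1,3-dioxine F2, a reagent of proven γ-selectivity. Its Mukaiyama–Michael addition to 12 (Me3SiOTf cat., −78 °C) would give (2S)-2-Ar-6-[(2,2-dimethyl-4-oxo-4H-1,3-dioxin-6-yl)methyl]-4-(trimethylsilyloxy)-3,6-dihydro-2H-pyran F3, and Saegusa oxidation with Pd(OAc)2 would give (2S)-2-Ar-6-[(2,2-dimethyl-4-oxo-4H-1,3-dioxin-6-yl)methyl]-2,3-dihydro-4H-pyran-4-one F4. The methylene of F4 lies between two vinylogous ester β-carbons and is the most acidic site, so alkylation with 14 (Cs2CO3, DMF, 0 °C to rt) would give 20.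

3. Step 6. Facial selectivity may be poor if the ortho methoxymethoxy oxygen chelates titanium and distorts the catalyst. The fallback sets out from 9 and comes back at 12, setting C2 by a reagent-controlled aldol reaction instead of a cycloaddition. Commercial (E)-4-chlorobut-3-en-2-one would be enolized with Ipc2BCl and iPr2NEt (the enantiomer of the borane that directs addition to the Si face of 9) and added to 9 to give (1E,5S)-1-chloro-5-hydroxy-5-Ar-pent-1-en-3-one F5. Intramolecular oxa-Michael addition of the hydroxyl with loss of chloride (iPr2NEt, CH2Cl2, with Me3SiOTf as promoter if needed) would close ring C and give 12.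

**Further compounds**

F1 | step 11 | methyl 4-[(2S)-2-Ar-4-oxo-3,4-dihydro-2H-pyran-6-yl]-7-methyl-3-oxooct-6-enoate (mixture at C4 of the chain) | C=CC(C)(C)c1ccc(OCOC)c([C@@H]2CC(=O)C=C(C(CC=C(C)C)C(=O)CC(=O)OC)O2)c1
F2 | step 9 | 2,2-dimethyl-6-methylidene-4-(trimethylsilyloxy)-6H-1,3-dioxine | C=C1C=C(O[Si](C)(C)C)OC(C)(C)O1
F3 | step 9 | (2S)-2-Ar-6-[(2,2-dimethyl-4-oxo-4H-1,3-dioxin-6-yl)methyl]-4-(trimethylsilyloxy)-3,6-dihydro-2H-pyran (mixture at C6) | C=CC(C)(C)c1ccc(OCOC)c([C@@H]2CC(O[Si](C)(C)C)=CC(CC3=CC(=O)OC(C)(C)O3)O2)c1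
F4 | step 9 | (2S)-2-Ar-6-[(2,2-dimethyl-4-oxo-4H-1,3-dioxin-6-yl)methyl]-2,3-dihydro-4H-pyran-4-one | C=CC(C)(C)c1ccc(OCOC)c([C@@H]2CC(=O)C=C(CC3=CC(=O)OC(C)(C)O3)O2)c1
F5 | step 6 | (1E,5S)-1-chloro-5-hydroxy-5-[2-(methoxymethoxy)-5-(2-methylbut-3-en-2-yl)phenyl]pent-1-en-3-one | C=CC(C)(C)c1ccc(OCOC)c([C@@H](O)CC(=O)/C=C/Cl)c1
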